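4 quantities are asked of this flask, and we try to reach the solid substrate through one ratio.

| flask | solid substrate | partner | remark | time |
|---|---|---|---|---|
| gamma | 0.020 M | 0.016 M | the very flask that is asked about, followed so far |  |
| alpha | 0.040 M | 0.016 M | run made earlier |  |
| flask | 0.020 M | 0.0160 M |  | 30 min |

| run | time / min | solid substrate / % | single product / % | double product / % |
|---|---|---|---|---|
| gamma | 0.667 | 93 | 0 | 2 |
| gamma | 1.33 | 89 | 2 | 4 |
| gamma | 2.00 | 82 | 2 | 4 |
| gamma | 2.50 | 80 | 1 | 3 |
| gamma | 3.00 | 76 | 0 | 8 |
| gamma | 4.00 | 67 | 0 | 8 |
| alpha | 5.00 | 77 | 0 | 4 |
| alpha | 10.0 | 73 | 0 | 4 |
| alpha | 15.0 | 74 | 0 | 5 |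
| alpha | 20.0 | 72 | 0 | 3 |
| alpha | 25.0 | 74 | 0 | 6 |
| alpha | 30.0 | 70 | 2 | 4 |

(standard deviation of a reading: 1.5 percentage points)

- the solid substrate standing at 30 min, as a percentage of the solid substrate charged (only what is still solid)
- the single product standing at 30 min, as a percentage of the solid substrate charged
- the double product standing at 30 min, as a percentage of the solid substrate charged
- the triple product standing at 30 min, as a percentage of the solid substrate charged

- given per volume of solution although it is solid: solid substrate
- what was read earlier has a scatter of 1.5 percentage points, one standard deviation
- at the start none of the solid substrate is in solution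

In alpha the solid substrate reads 73% at 10.0 min and 70% at 30.0 min, so it has nearly stopped with solid still present. We take the partner to be the limiting reagent and define Φ, the moles of solid substrate gone per mole of partner charged. Averaging alpha's last 5 readings gives

Φ = 0.685

This flask has alpha's [partner] but half its solid substrate, so Φ folds the charges into one share:

share gone = Φ[partner]/[solid substrate] = 54.8%, solid left = 45.2%

Is one number enough? For the solid substrate it is, if the flask gets there in time. Gamma, this same flask followed early, loses 0.0780 /min of its charge, and if that pace holds we estimate

crossing time = 7.02 min

Control should pass from the pace of dissolution to the partner at this crossing, and because it comes sooner than 30 min, we keep the ratio for this flask.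

The forecast, “Gamma finishes well before 30 min.”, gives 46% solid substrate, 1% single product, 9% double product and 21% triple product, its solid figure lying 0.8 percentage points above ours.

The flask gives 46.6% solid substrate, 0% single product, 8.35% double product and 16.4% triple product.

    starting material + partner → single product (k = 9.40 /M/s)
    partner + single product → double product (k = 17.0 /M/s)
    partner + double product → triple product (k = 1.60 /M/s)
    single product → over-reaction product (k = 0.0380 /s)
    single product ⇌ isomer of the product (K = 2.70, k = 0.00680 /s)
    solid substrate ⇌ starting material, rate k6*(cs6 - [starting material]) while solid is left; crystals form when [starting material] > cs6 (solubility = 2.90 mM, k = 0.0110 /s)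

In this flask, half of the making of single product is done by 2.44 min, far sooner than 30 min. Φ from this flask's own result is 0.667. The neighbour flask charged with 0.027 M of partner departs from it: our Φ gives 7.52% solid left, but that flask holds 27.0%, a ratio of 0.541.

The runs are calculated from invented constants; the scatter is artificial.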